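The pyranone ring (ring C) is closed last, at the aryl ether bond O1–C8a. The precursor is an open-chain (S)-β-hydroxy ketone whose ring A bears a triflate on C8a, the one ring A carbon flanked by the acyl-bearing C4a and the geranyl-bearing C8. An intramolecular palladium-catalysed C–O coupling joins the C2 carbinol oxygen to C8a. In one operation it closes ring C, fixes the 8-geranyl (not 6-geranyl) regiochemistry and keeps the C2 stereocentre, set by a catalytic asymmetric Mukaiyama aldol addition, because the C2–O bond is never broken. Ring A comes from symmetric 2,4,6-trihydroxyacetophenone.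

Key step: step 7

Remark: flavanone numbering is used throughout (O1, C2, C3, C4, C4a, C5 to C8, C8a; ring A is the phloroglucinol ring, ring C the pyranone ring); geranyl means (2E)-3,7-dimethylocta-2,6-dien-1-yl; the target is the (2S) enantiomer.
Assumption: of the two antipodes of the bisphosphoramide catalyst in step 6, the one that directs the enol ether to the Si face of aldehyde 9 is used, since Si-face attack gives the (S)-carbinol.

Step 1
Reactants: 1 2,4,6-trihydroxyacetophenone; 2 geranyl bromide
Product: 3 1-(3-geranyl-2,4,6-trihydroxyphenyl)ethan-1-one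
Conditions: DBU (1.0 equiv), 2 (0.9 equiv), THF, 0 °C to rt
Reagents that add atoms: none
Why: C-alkylation of the ambident acylphloroglucinol anion (phenolate C-allylation by SN2 at the primary allylic bromide, so the E alkene is kept) should give a single mono-C-geranyl isomer because the two free ring positions of 1 are equivalent, and the slight deficit of bromide limits double alkylation.

Step 2
Reactants: 3 1-(3-geranyl-2,4,6-trihydroxyphenyl)ethan-1-one; 4 geraniol
Product: 5 1-[3-geranyl-4-(geranyloxy)-2,6-dihydroxyphenyl]ethan-1-one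
Conditions: PPh3, DIAD, THF, 0 °C to rt
Reagents that add atoms: none
Why: Mitsunobu etherification should take place at the 4-OH, which is para to the acetyl group and the most acidic phenol of the acylphloroglucinol, while the neutral conditions exclude further C-alkylation and the SN2 displacement at the primary allylic carbon keeps the E geometry.

Step 3
Reactants: 5 1-[3-geranyl-4-(geranyloxy)-2,6-dihydroxyphenyl]ethan-1-one
Product: 6 1-[3-geranyl-4-(geranyloxy)-2-hydroxy-6-(triisopropylsilyloxy)phenyl]ethan-1-one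
Conditions: TIPSCl (1.05 equiv), imidazole, DMF, 0 °C
Reagents that add atoms: chlorotriisopropylsilane (TIPSCl), CC(C)[Si](Cl)(C(C)C)C(C)C
Why: Silylation of a phenol with a bulky silyl chloride should go to O6, whose ring neighbour is a hydrogen, and leave the 2-OH, which is flanked by the geranyl chain and held in a hydrogen bond to the carbonyl group.

Step 4
Reactants: 6 1-[3-geranyl-4-(geranyloxy)-2-hydroxy-6-(triisopropylsilyloxy)phenyl]ethan-1-one
Product: 7 2-acetyl-6-geranyl-5-(geranyloxy)-3-(triisopropylsilyloxy)phenyl trifluoromethanesulfonate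
Conditions: Tf2O, pyridine, CH2Cl2, –20 to 0 °C
Reagents that add atoms: trifluoromethanesulfonic anhydride (Tf2O), O=S(=O)(OS(=O)(=O)C(F)(F)F)C(F)(F)F
Why: Triflation of the only remaining phenol turns the oxygen on the future C8a into a leaving group, with excess pyridine buffering the acid away from the geranyl alkenes.

Step 5
Reactants: 7 2-acetyl-6-geranyl-5-(geranyloxy)-3-(triisopropylsilyloxy)phenyl trifluoromethanesulfonate
Product: 8 6-geranyl-5-(geranyloxy)-3-(triisopropylsilyloxy)-2-[1-(trimethylsilyloxy)ethenyl]phenyl trifluoromethanesulfonate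
Conditions: TMSOTf, Et3N, CH2Cl2, 0 °C
Reagents that add atoms: trimethylsilyl trifluoromethanesulfonate (TMSOTf), C[Si](C)(C)OS(=O)(=O)C(F)(F)F
Why: Soft enolisation of the methyl ketone gives the terminal silyl enol ether without a free metal enolate, which avoids triflyl transfer from the neighbouring aryl triflate.

Step 6
Reactants: 8 6-geranyl-5-(geranyloxy)-3-(triisopropylsilyloxy)-2-[1-(trimethylsilyloxy)ethenyl]phenyl trifluoromethanesulfonate; 9 4-(tert-butyldimethylsilyloxy)benzaldehyde
Product: 11 2-{(3S)-3-[4-(tert-butyldimethylsilyloxy)phenyl]-3-hydroxypropanoyl}-6-geranyl-5-(geranyloxy)-3-(triisopropylsilyloxy)phenyl trifluoromethanesulfonate, via trichlorosilyl aldolate 10 (not isolated)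
Conditions: SiCl4 (1.5 equiv), chiral binaphthyldiamine-derived bisphosphoramide (5 mol %), iPr2NEt (10 mol %), CH2Cl2, –78 °C; then cold aq NaHCO3
Reagents that add atoms: none
Why: Lewis-base-catalysed asymmetric Mukaiyama aldol addition, in which the phosphoramide-bound trichlorosilyl cation activates the aromatic aldehyde and the chiral catalyst exposes its Si face to the enol ether, should set the (S)-carbinol (the future C2) and release the free aldol on bicarbonate work-up.

Step 7
Reactants: 11 2-{(3S)-3-[4-(tert-butyldimethylsilyloxy)phenyl]-3-hydroxypropanoyl}-6-geranyl-5-(geranyloxy)-3-(triisopropylsilyloxy)phenyl trifluoromethanesulfonate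
Product: 12 (2S)-2-[4-(tert-butyldimethylsilyloxy)phenyl]-8-geranyl-7-(geranyloxy)-5-(triisopropylsilyloxy)chroman-4-one
Conditions: Pd(OAc)2 (5 mol %), 2-(di-tert-butylphosphino)-1,1'-binaphthyl (6 mol %), K3PO4 (2 equiv), toluene, 60 °C
Reagents that add atoms: none
Why: Zerovalent palladium, formed in situ from Pd(OAc)2 and the phosphine, should insert into the C8a–OTf bond, which the ortho acyl group activates, after which phosphate-assisted exchange of triflate for the C2 alkoxide and C–O reductive elimination from the aryl alkoxide complex of divalent palladium form the O1–C8a bond. The closest known reaction type is the intramolecular Buchwald–Hartwig etherification of aryl halides and triflates with secondary alcohols, which carries the carbinol configuration through unchanged. Ring C is closed as a six-membered ring (formally 6-exo attack of O1 on the arene carbon C8a) by reductive elimination from a seven-membered palladacycle, and no other ring size is within reach. No stereocentre is made, and C2 keeps the (S) configuration from step 6 because only the O–H bond of the carbinol reacts. The step needs site selectivity for C8a over the oxygen-bearing C5, which is secured because only C8a carries a leaving group while O5 is silylated, and it needs chemoselectivity over β-hydride elimination, retro-aldol cleavage, dehydration and ionisation of the geranyl aryl ether, for which the bulky electron-rich phosphine, the weak heterogeneous base and the fast oxidative addition at the acyl-activated triflate are relied on.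

Step 8
Reactants: 12 (2S)-2-[4-(tert-butyldimethylsilyloxy)phenyl]-8-geranyl-7-(geranyloxy)-5-(triisopropylsilyloxy)chroman-4-one
Product: 13 (2S)-8-geranyl-7-(geranyloxy)-5-hydroxy-2-(4-hydroxyphenyl)chroman-4-one
Conditions: TBAF (2.5 equiv), AcOH (2.5 equiv), THF, 0 °C
Reagents that add atoms: none
Why: Fluoride should cleave both aryl silyl ethers, while the acetic acid buffer keeps the medium non-basic so that the flavanone does not open to the chalcone (no epimerisation at C2) and the allylic aryl ether and the alkenes stay untouched.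

Compound list
1 | 2,4,6-trihydroxyacetophenone | CC(=O)c1c(O)cc(O)cc1O | starting material
2 | geranyl bromide, (2E)-1-bromo-3,7-dimethylocta-2,6-diene | CC(C)=CCC/C(C)=C/CBr | starting material
3 | 1-(3-geranyl-2,4,6-trihydroxyphenyl)ethan-1-one | CC(=O)c1c(O)cc(O)c(C/C=C(\C)CCC=C(C)C)c1O | intermediate
4 | geraniol, (2E)-3,7-dimethylocta-2,6-dien-1-ol | CC(C)=CCC/C(C)=C/CO | starting material
5 | 1-[3-geranyl-4-(geranyloxy)-2,6-dihydroxyphenyl]ethan-1-one | CC(=O)c1c(O)cc(OC/C=C(\C)CCC=C(C)C)c(C/C=C(\C)CCC=C(C)C)c1O | intermediate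
6 | 1-[3-geranyl-4-(geranyloxy)-2-hydroxy-6-(triisopropylsilyloxy)phenyl]ethan-1-one | CC(=O)c1c(O[Si](C(C)C)(C(C)C)C(C)C)cc(OC/C=C(\C)CCC=C(C)C)c(C/C=C(\C)CCC=C(C)C)c1O | intermediate
7 | 2-acetyl-6-geranyl-5-(geranyloxy)-3-(triisopropylsilyloxy)phenyl trifluoromethanesulfonate | CC(=O)c1c(O[Si](C(C)C)(C(C)C)C(C)C)cc(OC/C=C(\C)CCC=C(C)C)c(C/C=C(\C)CCC=C(C)C)c1OS(=O)(=O)C(F)(F)F | intermediate
8 | 6-geranyl-5-(geranyloxy)-3-(triisopropylsilyloxy)-2-[1-(trimethylsilyloxy)ethenyl]phenyl trifluoromethanesulfonate | C=C(O[Si](C)(C)C)c1c(O[Si](C(C)C)(C(C)C)C(C)C)cc(OC/C=C(\C)CCC=C(C)C)c(C/C=C(\C)CCC=C(C)C)c1OS(=O)(=O)C(F)(F)F | intermediate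
9 | 4-(tert-butyldimethylsilyloxy)benzaldehyde | O=Cc1ccc(O[Si](C)(C)C(C)(C)C)cc1 | starting material
10 | trichlorosilyl aldolate, the O-trichlorosilyl ether of 11 (formed in the flask, silicon from SiCl4) | O=C(C[C@H](O[Si](Cl)(Cl)Cl)c1ccc(O[Si](C)(C)C(C)(C)C)cc1)c1c(O[Si](C(C)C)(C(C)C)C(C)C)cc(OC/C=C(\C)CCC=C(C)C)c(C/C=C(\C)CCC=C(C)C)c1OS(=O)(=O)C(F)(F)F | intermediate
11 | 2-{(3S)-3-[4-(tert-butyldimethylsilyloxy)phenyl]-3-hydroxypropanoyl}-6-geranyl-5-(geranyloxy)-3-(triisopropylsilyloxy)phenyl trifluoromethanesulfonate | O=C(C[C@H](O)c1ccc(O[Si](C)(C)C(C)(C)C)cc1)c1c(O[Si](C(C)C)(C(C)C)C(C)C)cc(OC/C=C(\C)CCC=C(C)C)c(C/C=C(\C)CCC=C(C)C)c1OS(=O)(=O)C(F)(F)F | intermediate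
12 | (2S)-2-[4-(tert-butyldimethylsilyloxy)phenyl]-8-geranyl-7-(geranyloxy)-5-(triisopropylsilyloxy)chroman-4-one | CC(C)=CCC/C(C)=C/COc1cc(O[Si](C(C)C)(C(C)C)C(C)C)c2c(c1C/C=C(\C)CCC=C(C)C)O[C@H](c1ccc(O[Si](C)(C)C(C)(C)C)cc1)CC2=O | intermediate
13 | (2S)-8-geranyl-7-(geranyloxy)-5-hydroxy-2-(4-hydroxyphenyl)chroman-4-one | CC(C)=CCC/C(C)=C/COc1cc(O)c2c(c1C/C=C(\C)CCC=C(C)C)O[C@H](c1ccc(O)cc1)CC2=O | target

Total step count: 8. Longest linear sequence: 8 steps (1 to 13).

Steps most likely to fail

Step 7 (key ring closure). The β-hydroxy ketone may not survive base at the coupling temperature: retro-aldol cleavage or dehydration to the enone could outrun ring closure, or the palladium alkoxide could undergo β-hydride elimination. The fallback takes the carbonyl group out of play and sets out from 11. Reduction (NaBH4, MeOH, –20 °C) would give the 1,3-diol F1 as a mixture of epimers at the new carbinol carbon. The same palladium-catalysed C–O coupling, in which only the C2 hydroxyl can reach C8a through a six-membered ring, would then give the flavan-4-ol F2. Oxidation with Dess–Martin periodinane (NaHCO3-buffered CH2Cl2, 0 °C) comes back to the route at 12.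

Step 6 (asymmetric aldol addition). Facial selectivity may be poor, or the hindered enol ether may add sluggishly to the electron-rich aldehyde. The fallback sets the carbinol by epoxidation and reductive opening and sets out from 7. Aldol addition of its lithium enolate to 9 (LiN(SiMe3)2, THF, –78 °C) would give the racemic aldol F3. Mesylation and elimination (MsCl, Et3N, CH2Cl2, 0 °C to rt) would lead through the mesylate F4 to the (E)-chalcone F5. Juliá–Colonna epoxidation with poly-D-leucine (urea–H2O2, DBU, THF) is expected to give the (2S,3R)-epoxy ketone F6. Reductive cleavage of the C–O bond next to the carbonyl group (SmI2, THF–MeOH, –90 °C) comes back to the route at 11.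

Step 2 (site-selective O-geranylation). Etherification may spread over the 4-OH and 6-OH of 3, since the 4-OH now has the geranyl chain as neighbour. The fallback inverts the order of the two geranylations and sets out from 1. Mitsunobu reaction of the unhindered, symmetric triol with 4 (PPh3, DIAD, THF, 0 °C) would give the 4-O-geranyl ether F7, in which the two free ring positions are again equivalent. C-geranylation with 2 (DBU, THF, 0 °C to rt) comes back to the route at 5.

Further compounds
F1 | step 7 | 2-{(3S)-3-[4-(tert-butyldimethylsilyloxy)phenyl]-1,3-dihydroxypropyl}-6-geranyl-5-(geranyloxy)-3-(triisopropylsilyloxy)phenyl trifluoromethanesulfonate (both epimers at C1 of the propyl chain) | OC(C[C@H](O)c1ccc(O[Si](C)(C)C(C)(C)C)cc1)c1c(O[Si](C(C)C)(C(C)C)C(C)C)cc(OC/C=C(\C)CCC=C(C)C)c(C/C=C(\C)CCC=C(C)C)c1OS(=O)(=O)C(F)(F)F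
F2 | step 7 | (2S)-2-[4-(tert-butyldimethylsilyloxy)phenyl]-8-geranyl-7-(geranyloxy)-5-(triisopropylsilyloxy)chroman-4-ol (both epimers at C4) | CC(C)=CCC/C(C)=C/COc1cc(O[Si](C(C)C)(C(C)C)C(C)C)c2c(c1C/C=C(\C)CCC=C(C)C)O[C@H](c1ccc(O[Si](C)(C)C(C)(C)C)cc1)CC2O
F3 | step 6 | racemic 2-{3-[4-(tert-butyldimethylsilyloxy)phenyl]-3-hydroxypropanoyl}-6-geranyl-5-(geranyloxy)-3-(triisopropylsilyloxy)phenyl trifluoromethanesulfonate | O=C(CC(O)c1ccc(O[Si](C)(C)C(C)(C)C)cc1)c1c(O[Si](C(C)C)(C(C)C)C(C)C)cc(OC/C=C(\C)CCC=C(C)C)c(C/C=C(\C)CCC=C(C)C)c1OS(=O)(=O)C(F)(F)F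
F4 | step 6 | racemic 2-{3-[4-(tert-butyldimethylsilyloxy)phenyl]-3-(methanesulfonyloxy)propanoyl}-6-geranyl-5-(geranyloxy)-3-(triisopropylsilyloxy)phenyl trifluoromethanesulfonate | O=C(CC(OS(C)(=O)=O)c1ccc(O[Si](C)(C)C(C)(C)C)cc1)c1c(O[Si](C(C)C)(C(C)C)C(C)C)cc(OC/C=C(\C)CCC=C(C)C)c(C/C=C(\C)CCC=C(C)C)c1OS(=O)(=O)C(F)(F)F
F5 | step 6 | 2-{(2E)-3-[4-(tert-butyldimethylsilyloxy)phenyl]prop-2-enoyl}-6-geranyl-5-(geranyloxy)-3-(triisopropylsilyloxy)phenyl trifluoromethanesulfonate | O=C(/C=C/c1ccc(O[Si](C)(C)C(C)(C)C)cc1)c1c(O[Si](C(C)C)(C(C)C)C(C)C)cc(OC/C=C(\C)CCC=C(C)C)c(C/C=C(\C)CCC=C(C)C)c1OS(=O)(=O)C(F)(F)F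
F6 | step 6 | 2-({(2S,3R)-3-[4-(tert-butyldimethylsilyloxy)phenyl]oxiran-2-yl}carbonyl)-6-geranyl-5-(geranyloxy)-3-(triisopropylsilyloxy)phenyl trifluoromethanesulfonate | O=C([C@H]2O[C@@H]2c2ccc(O[Si](C)(C)C(C)(C)C)cc2)c1c(O[Si](C(C)C)(C(C)C)C(C)C)cc(OC/C=C(\C)CCC=C(C)C)c(C/C=C(\C)CCC=C(C)C)c1OS(=O)(=O)C(F)(F)F
F7 | step 2 | 1-[4-(geranyloxy)-2,6-dihydroxyphenyl]ethan-1-one | CC(=O)c1c(O)cc(OC/C=C(\C)CCC=C(C)C)cc1O
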